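I kept the books in millimoles of catalyst per litre, because the loading is counted on the left-handed substrate and so the charge changes from flask to flask.

common to all: free catalyst 2.5 mol%; impurity 0.63 mM
- Friday's: left-handed substrate 0.025 M; right-handed substrate 0.025 M; gas 3 mM (held); run made earlier
- Saturday's: left-handed substrate 0.10 M; right-handed substrate 0.10 M; gas 3 mM (held); run made earlier
- flask: left-handed substrate 0.050 M; right-handed substrate 0.050 M; gas 3.0 mM (held)

| run | time / min | left-handed product / % | left-handed substrate / % |
|---|---|---|---|
| Friday's | 1.33 | 3 | 48 |
| Friday's | 4.00 | 1 | 49 |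
| Friday's | 6.00 | 4 | 50 |
| Friday's | 10.0 | 4 | 49 |
| Friday's | 15.0 | 5 | 44 |
| Friday's | 20.0 | 0 | 48 |
| Friday's | 25.0 | 3 | 43 |
| Saturday's | 3.00 | 34 | 16 |
| Saturday's | 6.00 | 50 | 0 |
| Saturday's | 10.0 | 52 | 0 |
| Saturday's | 15.0 | 49 | 2 |
| Saturday's | 20.0 | 51 | 4 |
| Saturday's | 25.0 | 49 | 1 |

(readings scatter by 2 percentage points)

- free catalyst is single-handed; left-handed substrate and right-handed substrate are mirror images of each other, charged as a racemate, each of them at the stated concentration
- at the start none of the gas is in solution

1. apparent order in free catalyst when 10 % of the left-handed substrate and right-handed substrate together are converted (percent change of the rate of making left-handed product for one percent more free catalyst charged)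
2. factor on the rate of making left-handed product when 10 % of the left-handed substrate and right-handed substrate together are converted if free catalyst is charged twice over

Friday's flask held 0.625 mM of free catalyst against 0.63 mM of impurity, and its left-handed product read 3 % at 25.0 min, with a scatter of 2 percentage points. Saturday's flask held 2.50 mM against the same impurity and its left-handed substrate read 0 % at 6.00 min. So I booked the impurity as a poison taking one free catalyst each, and carried the balance forward:

Friday: −0.00500 mM

Saturday: 1.87 mM

This flask: 1.25 mM − 0.63 mM = 0.620 mM

That balance is the working catalyst, the free catalyst charged less the impurity. If the rate follows it: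

order = c(free catalyst charged) / working catalyst = 2.02

doubled charge: factor = 3.02

Saturday's first reading, 34 % at 3.00 min, averages 0.0227 M min⁻¹. Gas crossing into solution may hold a rate like that, so I expected the flask to come in under both figures.

The forecast gave 2 and 3 from a different charge, reckoning that “each impurity seems to kill two catalysts”, where I booked one to one.

The simulation gave 1.4 and 1.63, the order below my 2.02 and the factor below my 3.02.

    free catalyst + left-handed substrate ⇌ catalyst intermediate A (K = 121 L mol⁻¹, k = 24.3 L mol⁻¹ s⁻¹)
    free catalyst + right-handed substrate ⇌ catalyst intermediate B (K = 12.0 L mol⁻¹, k = 591 L mol⁻¹ s⁻¹)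
    reagent + catalyst intermediate A → free catalyst + left-handed product (k = 995 L mol⁻¹ s⁻¹)
    reagent + catalyst intermediate B → free catalyst + right-handed product (k = 69.3 L mol⁻¹ s⁻¹)
    free catalyst + impurity → spent catalyst (k = 2010 L mol⁻¹ s⁻¹)
    gas ⇌ reagent, rate k6*(csat - [reagent]) (kL = 0.154 s⁻¹)

In this flask the passing of free catalyst and impurity into spent catalyst ran alongside the making of left-handed product: at 2.00 min impurity stood at 0 % of its charge, spent catalyst at 50.4 % of the catalyst charged, and left-handed substrate still at 23.9 %. Earlier, at 0.638 min, this flask made left-handed product at 0.0143 M min⁻¹, which is 23.0 min⁻¹ per working catalyst as I reckoned it, a rate at one moment and faster than the 12.1 min⁻¹ averaged up to Saturday's first reading.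

The earlier runs and the new flask stem from a simulated flask on assumed constants.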